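**Remarks.** (a) Carbon numbers are those of the eremophilane skeleton: ring A is C1–C5 plus C10, ring B is C5–C10, with methyl groups on C4 and C5 and the isopropenyl group on C7. A carbon of an open-chain precursor is called by the number it has in the target. β is the face of the C5 methyl. The target is then 3α,9α-diacyloxy-8α-hydroxy-4β,5β-dimethyl-7α-isopropenyl-10αH, i.e. (3R,4R,5R,7S,8R,9S,10R). (b) Assumption: in the oxazaborolidine-catalysed reduction (step 8) the branched alkenyl group is taken to act as the large substituent of ketone 12.

## Analysis of the target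

The target is a trans-fused decalin of the eremophilane type. It carries methyl groups on C4 and on the quaternary ring-fusion carbon C5, an isopropenyl group on C7, a free hydroxyl on C8 and (Z)-hex-2-enoyl esters on O3 and O9. There are seven stereocentres (C3, C4, C5, C7, C8, C9, C10). With the C5 methyl as β, H10 is α (trans fusion), the C4 methyl is β, and O3, O8, O9 and the C7 substituent are all α. In the all-chair form O3, the C4 methyl, O9 and the isopropenyl group are therefore equatorial, and only the C8 hydroxyl and the angular methyl are axial. The sensitive groups are the two (Z)-enoates (isomerisation to E, conjugate addition), the cis-8,9-diol monoester (acyl migration) and the isopropenyl group, which moves into conjugation whenever C8 is a ketone. The difficulties are the quaternary C5 flanked by two stereocentres, the pattern of four substituted carbons on ring B, and the need to tell three secondary hydroxyls apart. The strategy rests on the vicinal pair C5/C10 across the ring fusion and on the fact that C3–C4 can be carried as an alkene. C5–C10 is then the σ-bond of a [3,3] shift of an allylic C3–O ester whose acyl carbon is C9, and if that ester is a δ-lactone the same shift closes ring A. The C3 oxygen and the C4 hydrogen return later by hydroboration, and the carboxyl carbon becomes C9 of ring B.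

## Retrosynthetic reasoning

**Ester C–O bonds and the (Z)-alkenes.** Target 32 is cut at the two acyl–oxygen bonds, and the (Z)-alkenes are traced back to alkynes: 32 from bis-ynoate 31, and 31 from triol 29 and acid 30. A (Z)-enoic acid would risk isomerisation during activation, so the geometry is set last by semihydrogenation. The acylation has to reach the equatorial 3- and 9-hydroxyls and leave the axial, doubly flanked 8-hydroxyl free.

**C8–H and C7–C11.** Triol 29 comes from bis-silyl ether 28, and 28 from ketone 27 by hydride delivery to C8. Ketone 27 is cut at C7–C11 into ketone 25 and bromide 26. The C8 carbonyl is the only handle that activates C7, and it lets the axial 8α-hydroxyl be made by equatorial attack of a bulky hydride. The forward coupling must take the enolate on the C7 side and leave the alkene out of conjugation.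

**Oxidation level at C8 and the C3–O and C4–H bonds.** Ketone 25 comes from alcohol 24, and 24 from triol 23 by silylation of the two equatorial hydroxyls. Triol 23 is cut at C3–O and C4–H to diol 22, since syn-hydroboration of the C3=C4 bond from the face opposite the axial C5 methyl gives 3α-OH and 4β-CH3 in one step. Doing this after ring B is closed uses the rigid trans-decalin for facial control.

**C8–C9.** Diol 22 is opened between the two carbinol carbons to dialdehyde 21. The cut is made there because a reductive carbonyl coupling forms the bond and both oxygens together, and because a 9β-oxygen would be syn-axial to the C5 methyl. Dialdehyde 21 comes from diol 20 by oxidation under basic, cold conditions to protect C10; 20 comes from aldehyde acid 19, and 19 from acetal acid 18.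

**C5–C10, the key disconnection.** Acid 18 is cut between the quaternary C5 and C10, through silyl ester 17, to ketene acetal 16 of lactone 15. This bond is chosen because it joins the two ring-fusion centres. A [3,3] shift makes it, closes ring A and leaves the C3=C4 alkene and the C9 carboxyl. The forward step must transfer the single C3 stereocentre to C5 and C10 and place the C5 methyl cis to the carboxyl, which the (Z)-alkene and the ring-enforced boat should do.

**Lactone C–O and the C3 stereocentre.** Lactone 15 comes from hydroxy ester 13 through hydroxy acid 14, and 13 from ketone 12 by enantioselective reduction. The one stereocentre that catalysis has to set is thus a secondary allylic carbinol next to a branched alkenyl group, a good case for an oxazaborolidine catalyst.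

**C2–C3.** Ketone 12 is cut at the acyl–alkyl bond into acid 8 (used as its chloride 11) and zinc reagent 10, made from bromide 9. An organozinc tolerates the ester and does not add to the enone.

**The tetrasubstituted alkene.** Acid 8 comes from ester 7, and 7 from iodide 6 by methyl cross-coupling. Iodide 6 comes from ynoate 5 by syn-carbocupration and iodination. Both methyl groups are delivered cis across the former triple bond, which fixes the (Z)-geometry that the key step needs.

**C–C bonds of the chain.** Ynoate 5 is cut into alkyne 3 and chloroformate 4, and 3 into bromide 1 and acetylide 2.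

## Alternatives that were turned down

**Alternative 1:** This plan disconnects C5–C10 and C6–C7 together, as an intramolecular Diels–Alder reaction of the acyclic triene A2. The 2-silyloxydiene C7=C8–C9=C10 adds to an α-substituted acrolein (C6=C5–CHO) across a four-carbon tether that already carries the C3 silyl ether and the C4 methyl, and heating should give the trans-fused angular aldehyde A1.
- For it: both rings and the C5/C10 pair arise in one step, and C3 and C4 are present from the start and can steer the facial selectivity. The C8 silyl enol ether of A1 is ideally placed for a Rubottom oxidation that would deliver the C9 oxygen and the C8 ketone directly. On the functionalisation of ring B this plan is stronger than the chosen one.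
- Against it: the angular carbon arrives as CHO and must be taken down to CH3 at a neopentyl position between C4 and C10, which costs several steps or forcing Wolff–Kishner conditions. An α-branched acrolein that must form a quaternary carbon is a sluggish dienophile, and Lewis acids that would speed it up endanger the silyloxydiene. The trans fusion depends on an endo preference of the formyl group that is not assured. A2 needs two stereocentres, a polymerisable enal and a stereodefined diene, so it is no shorter to make than lactone 15.
- Comparison: the chosen strategy brings the angular methyl at the right oxidation level and asks catalysis for one stereocentre only.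

**Alternative 2:** This plan disconnects C4–C5 and C1–C10. Ring A is added to a preformed ring B by an intermolecular Diels–Alder reaction of quinone A4 with silyloxydiene A5 under a chiral diol-modified TiCl2(O-i-Pr)2 catalyst. Acid (enol ether to C3 ketone) and base (equilibration of C4 and C10) in the same flask then give trione A3.
- For it: it is the most convergent plan. Two small achiral components give the whole bicycle with the quaternary C5 methyl in one catalytic asymmetric step, and the methoxy group directs the regiochemistry. In convergence and in steps to the bicyclic core it beats the chosen route.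
- Against it: A3 is wrongly oxidised for this target. The C6 carbonyl must be removed next to the quaternary carbon while two other ketones and a vinylogous ester are present, C7 is a nucleophilic sp2 carbon that still has to receive the isopropenyl group, and three carbonyls must be distinguished. The trans fusion relies on epimerising C10, but with an angular methyl the cis- and trans-fused diones are close in energy. The enantioselectivity with this unsymmetrical diene is not assured.
- Comparison: the chosen route never creates an oxygen at C6, sets the trans fusion kinetically in the [3,3] shift, and brings in O8 and O9 together.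

**Alternative 3:** This plan disconnects C4–C5 by a 1,2-shift. The enantiopure hydrindenedione A7 is homologated at its saturated five-ring ketone by addition of a selenium-stabilised ethyl anion, followed by AgBF4-promoted migration of the quaternary carbon C5 from C3 to C4. This enlarges the cyclopentanone to ring A and gives enedione A6.
- For it: the absolute configuration and the quaternary methyl come from one organocatalytic annulation, and the more substituted carbon is the one that normally migrates. The C4 methyl can settle equatorial (β) by enolisation, and A6 already holds the C3 and C8 oxygens. In steps to a bicyclic core, and in the reliability of the source of chirality, this alternative is stronger than the chosen route.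
- Against it: the addition must occur at a neopentyl ketone in the presence of an enone and uses stoichiometric selenium and silver. From A6 the C10 hydrogen and the C9 oxygen still have to come from the C9=C10 bond, which requires the C3 and C8 ketones to be differentiated first and C8 to be re-oxidised later. C3, C4, C9 and C10 are then set in four separate substrate-controlled operations.
- Comparison: the chosen strategy offers instead a trans fusion from a single stereospecific pericyclic step, one hydroboration that sets C3 and C4 together, and a ring closure that delivers O8 and O9 at once, so no carbonyl differentiation is needed.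

Key step: step 10

## Route

Step 1
Reactants: 1 2-(2-bromoethyl)-1,3-dioxolane; 2 lithium acetylide ethylenediamine complex
Product: 3 2-(but-3-yn-1-yl)-1,3-dioxolane
Conditions: DMSO, 10 °C → rt
Reagents that add atoms: none
Why: SN2 alkylation of the acetylide by the primary bromide; DMSO and the amine-complexed acetylide favour substitution over elimination, and the acetal is inert to base.

Step 2
Reactants: 3 2-(but-3-yn-1-yl)-1,3-dioxolane; 4 methyl chloroformate
Product: 5 methyl 5-(1,3-dioxolan-2-yl)pent-2-ynoate
Conditions: n-BuLi, THF, −78 °C; then 4, −78 → 0 °C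
Reagents that add atoms: none
Why: Deprotonation of the terminal alkyne and C-acylation of the lithium acetylide by the chloroformate (alkoxycarbonylation).

Step 3
Reactants: 5 methyl 5-(1,3-dioxolan-2-yl)pent-2-ynoate
Product: 6 methyl (2E)-5-(1,3-dioxolan-2-yl)-2-iodo-3-methylpent-2-enoate
Conditions: Me2CuLi (from CuI and MeLi), THF, −78 °C; then I2, THF, −78 → −40 °C
Reagents that add atoms: lithium dimethylcuprate, [Li+].C[Cu-]C; iodine, II
Why: syn-Carbocupration of the ynoate puts the new methyl on C5 cis to copper on C4, and iodinolysis of the alkenylcopper at −78 °C, before the copper allenoate can equilibrate, replaces copper by iodine with retention; the ester and the C6 chain therefore end up cis.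

Step 4
Reactants: 6 methyl (2E)-5-(1,3-dioxolan-2-yl)-2-iodo-3-methylpent-2-enoate
Product: 7 methyl (2Z)-5-(1,3-dioxolan-2-yl)-2,3-dimethylpent-2-enoate
Conditions: Me2Zn, PdCl2(dppf) (3 mol%), THF, 50 °C
Reagents that add atoms: dimethylzinc, C[Zn]C
Why: Negishi cross-coupling of the alkenyl iodide; oxidative addition to zerovalent palladium, transmetalation and reductive elimination all proceed with retention, so the two methyl groups are cis and the (Z)-tetrasubstituted alkene is fixed.

Step 5
Reactants: 7 methyl (2Z)-5-(1,3-dioxolan-2-yl)-2,3-dimethylpent-2-enoate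
Product: 8 (2Z)-5-(1,3-dioxolan-2-yl)-2,3-dimethylpent-2-enoic acid
Conditions: LiOH, THF/MeOH/H2O, 40 °C; then 0.5 M HCl to pH 4, 0 °C
Reagents that add atoms: lithium hydroxide, [Li+].[OH-]
Why: Saponification; the acetal is stable to base and should survive the brief cold acidification, and the fully substituted alkene has no lower-energy position to move to.

Step 6
Reactants: 9 ethyl 4-bromobutanoate
Product: 10 (4-ethoxy-4-oxobutyl)zinc bromide (THF solution)
Conditions: Zn dust (activated with BrCH2CH2Br and Me3SiCl), LiCl, THF, 40 °C
Reagents that add atoms: zinc, [Zn]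
Why: Direct insertion of zinc into the primary C–Br bond, accelerated by LiCl; the organozinc tolerates its own ester.

Step 7
Reactants: 8 (2Z)-5-(1,3-dioxolan-2-yl)-2,3-dimethylpent-2-enoic acid; 10 (4-ethoxy-4-oxobutyl)zinc bromide
Product: 12 ethyl (6Z)-9-(1,3-dioxolan-2-yl)-6,7-dimethyl-5-oxonon-6-enoate, via acid chloride 11 (not isolated)
Conditions: Me2C=C(Cl)NMe2, CH2Cl2, 0 °C → rt; then 10, Pd(PPh3)4 (3 mol%), THF, 0 °C → rt
Reagents that add atoms: 1-chloro-N,N,2-trimethylprop-1-en-1-amine, CC(C)=C(Cl)N(C)C (chlorine in 11 only)
Why: The α-chloroenamine makes the acid chloride under neutral conditions that spare the acetal; Pd-catalysed acylation of the alkylzinc (Negishi-type ketone synthesis) then forms C2–C3 without touching the ester or the alkene geometry.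

Step 8
Reactants: 12 ethyl (6Z)-9-(1,3-dioxolan-2-yl)-6,7-dimethyl-5-oxonon-6-enoate
Product: 13 ethyl (5S,6Z)-9-(1,3-dioxolan-2-yl)-5-hydroxy-6,7-dimethylnon-6-enoate
Conditions: (R)-2-methyl-CBS-oxazaborolidine (15 mol%), BH3·SMe2, THF, −30 °C; MeOH
Reagents that add atoms: none
Why: Corey–Bakshi–Shibata reduction; the ketone binds to the ring boron anti to the branched alkenyl group and hydride is delivered from the coordinated borane to the face that should give the (S)-carbinol at C3; the ester and the tetrasubstituted alkene react much more slowly at this temperature.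

Step 9
Reactants: 13 ethyl (5S,6Z)-9-(1,3-dioxolan-2-yl)-5-hydroxy-6,7-dimethylnon-6-enoate
Product: 15 (6S)-6-[(2Z)-5-(1,3-dioxolan-2-yl)-3-methylpent-2-en-2-yl]oxan-2-one, via hydroxy acid 14 (not isolated)
Conditions: LiOH, THF/H2O, 0 °C → rt; 0.5 M HCl to pH 4–5, 0 °C; then EDC·HCl, DMAP (0.2 equiv), CH2Cl2, rt
Reagents that add atoms: lithium hydroxide, [Li+].[OH-] (oxygen in 14 only)
Why: Saponification and carbodiimide lactonisation (Steglich type) close the δ-lactone through O3; strong acid, which could ionise the allylic C3–O bond, is avoided, and C3 is not a reacting centre, so its configuration is retained.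

Step 10
Reactants: 15 (6S)-6-[(2Z)-5-(1,3-dioxolan-2-yl)-3-methylpent-2-en-2-yl]oxan-2-one
Product: 18 (1R,2S)-2-[2-(1,3-dioxolan-2-yl)ethyl]-2,3-dimethylcyclohex-3-ene-1-carboxylic acid, via silyl ketene acetal 16 (not isolated), via trimethylsilyl ester 17 (not isolated)
Conditions: LiN(i-Pr)2, Me3SiCl/Et3N (premixed), THF, −78 °C → rt; toluene, 100 °C; then MeOH/H2O
Reagents that add atoms: chlorotrimethylsilane, C[Si](C)(C)Cl (silicon in 16 and 17 only)
Why: LiN(i-Pr)2 removes the C10 proton of 15 in the presence of Me3SiCl, so the lactone enolate is O-silylated at once to the cyclic ketene acetal 16; on warming, the C4=C5 alkenyl group folds over the ring and a suprafacial [3,3] shift forms C5–C10 while C3–O breaks, giving silyl ester 17 and, after hydrolysis, acid 18. The closest known reaction type is the Ireland–Claisen rearrangement of lactone-derived silyl ketene acetals that carry an alkenyl group on the carbinol carbon, which gives cycloalkenecarboxylic acids. Ring A (six-membered, carbocyclic) is closed by the sigmatropic C5–C10 bond with C1–C2 as the existing tether; C3 and C10 are then the bridgeheads of a bicyclo[2.2.2]octane-like array, so only a boat transition state is possible. C10 is controlled by the fixed ketene acetal geometry (C1 cis to the ring oxygen) together with the (S)-C3 centre, since the new bond must form on the face of the allyl unit from which the oxygen departs. C5 is controlled by the (Z)-geometry of C4=C5: in the boat the C6 chain, cis to C3, lies over C1 and the C5 methyl lies over H10, so the methyl ends cis to the C9 carboxyl, which is the relationship needed for the trans ring fusion. The step needs complete chirality transfer from C3 and retention of the alkene geometry; the ring-enforced boat and the absence of acid, which could ionise the allylic C3–O bond, should secure both. The C3 stereocentre is consumed and reappears as the C3=C4 alkene.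

Step 11
Reactants: 18 (1R,2S)-2-[2-(1,3-dioxolan-2-yl)ethyl]-2,3-dimethylcyclohex-3-ene-1-carboxylic acid
Product: 19 (1R,2S)-2,3-dimethyl-2-(3-oxopropyl)cyclohex-3-ene-1-carboxylic acid
Conditions: 1 M HCl, THF, rt
Reagents that add atoms: water, O
Why: Acid-catalysed acetal hydrolysis; dilute aqueous acid at room temperature should not protonate the trisubstituted alkene, and C10 is not enolised at the carboxylic acid level.

Step 12
Reactants: 19 (1R,2S)-2,3-dimethyl-2-(3-oxopropyl)cyclohex-3-ene-1-carboxylic acid
Product: 20 3-[(1S,6R)-6-(hydroxymethyl)-1,2-dimethylcyclohex-2-en-1-yl]propan-1-ol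
Conditions: LiAlH4, THF, 0 °C → reflux
Reagents that add atoms: none
Why: Hydride reduction of the aldehyde and the carboxylic acid to the 1,6-diol; the isolated alkene is inert.

Step 13
Reactants: 20 3-[(1S,6R)-6-(hydroxymethyl)-1,2-dimethylcyclohex-2-en-1-yl]propan-1-ol
Product: 21 (1R,2S)-2,3-dimethyl-2-(3-oxopropyl)cyclohex-3-ene-1-carbaldehyde
Conditions: (COCl)2, DMSO, CH2Cl2, −78 °C; Et3N, −78 → 0 °C
Reagents that add atoms: none
Why: Double Swern oxidation; both aldehydes are released together under cold, weakly basic conditions, which should limit epimerisation at C10 and aldol reactions, and the crude dialdehyde is used at once.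

Step 14
Reactants: 21 (1R,2S)-2,3-dimethyl-2-(3-oxopropyl)cyclohex-3-ene-1-carbaldehyde
Product: 22 11,12,13-trinoreremophil-3-ene-8α,9α-diol (trans-fused; 5β-CH3, 10α-H)
Conditions: SmI2 (2.5 equiv), t-BuOH, THF, −78 °C → rt
Reagents that add atoms: none
Why: Intramolecular pinacol coupling by divalent samarium; the ketyl of the unhindered C8 aldehyde adds to the C9 aldehyde, the samarium-bridged diolate gives the cis-diol, and the C9 oxygen should take the equatorial α-position because a 9β-oxygen would be syn-axial to the C5 methyl; ring B closes as the trans-decalin because C5 and C10 are already set.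

Step 15
Reactants: 22 11,12,13-trinoreremophil-3-ene-8α,9α-diol
Product: 23 11,12,13-trinoreremophilane-3α,8α,9α-triol (4β-CH3, 5β-CH3, 10α-H)
Conditions: BH3·THF (4 equiv), THF, 0 °C → rt; NaOH, H2O2, 0 °C → rt
Reagents that add atoms: hydrogen peroxide, OO
Why: Hydroboration–oxidation of the trisubstituted alkene; boron adds to C3 and hydrogen to C4 syn from the α-face, opposite the axial C5 methyl, and oxidation with retention gives the equatorial 3α-OH and the equatorial 4β-CH3.

Step 16
Reactants: 23 11,12,13-trinoreremophilane-3α,8α,9α-triol
Product: 24 3α,9α-bis(tert-butyldimethylsilyloxy)-11,12,13-trinoreremophilan-8α-ol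
Conditions: t-BuMe2SiCl (2.4 equiv), imidazole, DMF, 0 °C → rt
Reagents that add atoms: tert-butyl(chloro)dimethylsilane, CC(C)(C)[Si](C)(C)Cl
Why: Silyl ether formation under kinetic control; the two equatorial hydroxyls (O3, O9) should react before the axial 8-OH, which is further shielded once O9 is silylated.

Step 17
Reactants: 24 3α,9α-bis(tert-butyldimethylsilyloxy)-11,12,13-trinoreremophilan-8α-ol
Product: 25 3α,9α-bis(tert-butyldimethylsilyloxy)-11,12,13-trinoreremophilan-8-one
Conditions: Dess–Martin periodinane, NaHCO3, CH2Cl2, rt
Reagents that add atoms: none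
Why: Dess–Martin oxidation of the axial secondary alcohol under buffered, non-epimerising conditions; C9 keeps its equatorial silyloxy group, which is also the more stable epimer.

Step 18
Reactants: 25 3α,9α-bis(tert-butyldimethylsilyloxy)-11,12,13-trinoreremophilan-8-one; 26 2-bromopropene
Product: 27 3α,9α-bis(tert-butyldimethylsilyloxy)-7βH-eremophil-11-en-8-one (7α-isopropenyl)
Conditions: LiN(SiMe3)2 (2.2 equiv), THF/toluene, −78 °C; Pd2(dba)3 (2.5 mol%), P(t-Bu)3 (6 mol%), 26, rt → 45 °C; AcOH, −78 °C
Reagents that add atoms: none
Why: Pd-catalysed α-alkenylation of a ketone enolate; the kinetic enolate forms at the C7 methylene and not at the hindered, oxygenated C9, and the alkenylpalladium bromide transmetalates to it and reductively eliminates. The product is held as its dienolate by the second equivalent of base; axial protonation at C7 on the cold quench should give the equatorial 7α-isopropenyl ketone with the alkene out of conjugation.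

Step 19
Reactants: 27 3α,9α-bis(tert-butyldimethylsilyloxy)-7βH-eremophil-11-en-8-one
Product: 28 3α,9α-bis(tert-butyldimethylsilyloxy)-7βH-eremophil-11-en-8α-ol
Conditions: LiBH(s-Bu)3, THF, −78 °C; MeOH, aq NH4Cl
Reagents that add atoms: none
Why: Reduction by a bulky trialkylborohydride; attack from the equatorial direction, away from the axial hydrogens on C6 and C10, should give the axial 8α-alcohol, cis to both neighbours; the cold quench limits silyl migration from O9.

Step 20
Reactants: 28 3α,9α-bis(tert-butyldimethylsilyloxy)-7βH-eremophil-11-en-8α-ol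
Product: 29 7βH-eremophil-11-ene-3α,8α,9α-triol
Conditions: n-Bu4NF, THF, rt → 45 °C
Reagents that add atoms: none
Why: Fluoride cleavage of both silyl ethers; no base-sensitive group is left at this stage, and any silyl migration is harmless because both groups are removed.

Step 21
Reactants: 29 7βH-eremophil-11-ene-3α,8α,9α-triol; 30 hex-2-ynoic acid
Product: 31 8α-hydroxy-7βH-eremophil-11-ene-3α,9α-diyl bis(hex-2-ynoate)
Conditions: 30 (2.3 equiv), EDC·HCl, DMAP (0.2 equiv), CH2Cl2, −10 °C → rt
Reagents that add atoms: none
Why: Steglich esterification; the equatorial 3- and 9-hydroxyls should be acylated before the axial 8-OH, which lies between the isopropenyl group and the new C9 ester, and the equatorial ester is also the favoured position should the acyl group migrate.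

Step 22
Reactants: 31 8α-hydroxy-7βH-eremophil-11-ene-3α,9α-diyl bis(hex-2-ynoate)
Product: 32 (3R,4R,5R,7S,8R,9S,10R)-8-hydroxyeremophil-11-ene-3,9-diyl bis[(2Z)-hex-2-enoate] (target, CNP0420276.1)
Conditions: H2 (1 atm), Pd/CaCO3 poisoned with Pb(OAc)2, quinoline, EtOAc, rt
Reagents that add atoms: none
Why: Lindlar-type semihydrogenation; syn-addition of hydrogen to each ynoate gives the (Z)-enoate, and the poisoned catalyst should reduce the 1,1-disubstituted isopropenyl alkene and the product enoates much more slowly, so the reaction is stopped after two equivalents of hydrogen.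

## Compound list

1 | 2-(2-bromoethyl)-1,3-dioxolane | BrCCC1OCCO1 | starting material
2 | lithium acetylide ethylenediamine complex | [Li]C#C.NCCN | starting material
3 | 2-(but-3-yn-1-yl)-1,3-dioxolane | C#CCCC1OCCO1 | intermediate
4 | methyl chloroformate | COC(=O)Cl | starting material
5 | methyl 5-(1,3-dioxolan-2-yl)pent-2-ynoate | COC(=O)C#CCCC1OCCO1 | intermediate
6 | methyl (2E)-5-(1,3-dioxolan-2-yl)-2-iodo-3-methylpent-2-enoate | COC(=O)/C(I)=C(C)\CCC1OCCO1 | intermediate
7 | methyl (2Z)-5-(1,3-dioxolan-2-yl)-2,3-dimethylpent-2-enoate | COC(=O)/C(C)=C(C)\CCC1OCCO1 | intermediate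
8 | (2Z)-5-(1,3-dioxolan-2-yl)-2,3-dimethylpent-2-enoic acid | OC(=O)/C(C)=C(C)\CCC1OCCO1 | intermediate
9 | ethyl 4-bromobutanoate | CCOC(=O)CCCBr | starting material
10 | (4-ethoxy-4-oxobutyl)zinc bromide | CCOC(=O)CCC[Zn]Br | intermediate
11 | (2Z)-5-(1,3-dioxolan-2-yl)-2,3-dimethylpent-2-enoyl chloride | ClC(=O)/C(C)=C(C)\CCC1OCCO1 | intermediate (not isolated)
12 | ethyl (6Z)-9-(1,3-dioxolan-2-yl)-6,7-dimethyl-5-oxonon-6-enoate | CCOC(=O)CCCC(=O)/C(C)=C(C)\CCC1OCCO1 | intermediate
13 | ethyl (5S,6Z)-9-(1,3-dioxolan-2-yl)-5-hydroxy-6,7-dimethylnon-6-enoate | CCOC(=O)CCC[C@H](O)/C(C)=C(C)\CCC1OCCO1 | intermediate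
14 | (5S,6Z)-9-(1,3-dioxolan-2-yl)-5-hydroxy-6,7-dimethylnon-6-enoic acid | OC(=O)CCC[C@H](O)/C(C)=C(C)\CCC1OCCO1 | intermediate (not isolated)
15 | (6S)-6-[(2Z)-5-(1,3-dioxolan-2-yl)-3-methylpent-2-en-2-yl]oxan-2-one | O=C1CCC[C@H](O1)/C(C)=C(C)\CCC1OCCO1 | intermediate
16 | trimethyl({(2S)-2-[(2Z)-5-(1,3-dioxolan-2-yl)-3-methylpent-2-en-2-yl]-3,4-dihydro-2H-pyran-6-yl}oxy)silane | C[Si](C)(C)OC1=CCC[C@H](O1)/C(C)=C(C)\CCC1OCCO1 | intermediate (not isolated)
17 | trimethylsilyl (1R,2S)-2-[2-(1,3-dioxolan-2-yl)ethyl]-2,3-dimethylcyclohex-3-ene-1-carboxylate | O1CCOC1CC[C@]2(C)C(C)=CCC[C@H]2C(=O)O[Si](C)(C)C | intermediate (not isolated)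
18 | (1R,2S)-2-[2-(1,3-dioxolan-2-yl)ethyl]-2,3-dimethylcyclohex-3-ene-1-carboxylic acid | O1CCOC1CC[C@]2(C)C(C)=CCC[C@H]2C(=O)O | intermediate
19 | (1R,2S)-2,3-dimethyl-2-(3-oxopropyl)cyclohex-3-ene-1-carboxylic acid | O=CCC[C@]1(C)C(C)=CCC[C@H]1C(=O)O | intermediate
20 | 3-[(1S,6R)-6-(hydroxymethyl)-1,2-dimethylcyclohex-2-en-1-yl]propan-1-ol | OCCC[C@]1(C)C(C)=CCC[C@H]1CO | intermediate
21 | (1R,2S)-2,3-dimethyl-2-(3-oxopropyl)cyclohex-3-ene-1-carbaldehyde | O=CCC[C@]1(C)C(C)=CCC[C@H]1C=O | intermediate
22 | 11,12,13-trinoreremophil-3-ene-8α,9α-diol (5β-CH3, 10α-H) | C1C[C@]2(C)C(C)=CCC[C@H]2[C@H](O)[C@@H]1O | intermediate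
23 | 11,12,13-trinoreremophilane-3α,8α,9α-triol (4β-CH3, 5β-CH3, 10α-H) | C1C[C@]2(C)[C@@H](C)[C@H](O)CC[C@H]2[C@H](O)[C@@H]1O | intermediate
24 | 3α,9α-bis(tert-butyldimethylsilyloxy)-11,12,13-trinoreremophilan-8α-ol | C1C[C@]2(C)[C@@H](C)[C@H](O[Si](C)(C)C(C)(C)C)CC[C@H]2[C@H](O[Si](C)(C)C(C)(C)C)[C@@H]1O | intermediate
25 | 3α,9α-bis(tert-butyldimethylsilyloxy)-11,12,13-trinoreremophilan-8-one | C1C[C@]2(C)[C@@H](C)[C@H](O[Si](C)(C)C(C)(C)C)CC[C@H]2[C@H](O[Si](C)(C)C(C)(C)C)C1=O | intermediate
26 | 2-bromopropene | CC(Br)=C | starting material
27 | 3α,9α-bis(tert-butyldimethylsilyloxy)-7βH-eremophil-11-en-8-one | C=C(C)[C@@H]1C[C@]2(C)[C@@H](C)[C@H](O[Si](C)(C)C(C)(C)C)CC[C@H]2[C@H](O[Si](C)(C)C(C)(C)C)C1=O | intermediate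
28 | 3α,9α-bis(tert-butyldimethylsilyloxy)-7βH-eremophil-11-en-8α-ol | C=C(C)[C@@H]1C[C@]2(C)[C@@H](C)[C@H](O[Si](C)(C)C(C)(C)C)CC[C@H]2[C@H](O[Si](C)(C)C(C)(C)C)[C@@H]1O | intermediate
29 | 7βH-eremophil-11-ene-3α,8α,9α-triol | C=C(C)[C@@H]1C[C@]2(C)[C@@H](C)[C@H](O)CC[C@H]2[C@H](O)[C@@H]1O | intermediate
30 | hex-2-ynoic acid | CCCC#CC(=O)O | starting material
31 | 8α-hydroxy-7βH-eremophil-11-ene-3α,9α-diyl bis(hex-2-ynoate) | C=C(C)[C@@H]1C[C@]2(C)[C@@H](C)[C@H](OC(=O)C#CCCC)CC[C@H]2[C@H](OC(=O)C#CCCC)[C@@H]1O | intermediate
32 | (1S,2R,3S,4aR,5R,6R,8aR)-2-hydroxy-4a,5-dimethyl-3-(prop-1-en-2-yl)decahydronaphthalene-1,6-diyl bis[(2Z)-hex-2-enoate] | C=C(C)[C@@H]1C[C@]2(C)[C@@H](C)[C@H](OC(=O)/C=C\CCC)CC[C@H]2[C@H](OC(=O)/C=C\CCC)[C@@H]1O | target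

## Step count and least certain steps

Total: 22 steps. Longest linear sequence: 21 steps (steps 1–5 and 7–22 from 1; step 6 is a one-step branch).

**Step 10 (key step).** The tetrasubstituted alkene terminus may slow the [3,3] shift so far that other processes take over. These are heterolysis of the allylic C3–O bond of 16 (recombination without stereocontrol, or 1,4-elimination to a dienoic acid) and loss of the ketene acetal by C-silylation or self-condensation during enolisation. The fallback sets out from 8 and returns at 18:
- Acid chloride 11 is coupled with Me2Zn under the Pd(PPh3)4 conditions of step 7 to the methyl ketone (3Z)-6-(1,3-dioxolan-2-yl)-3,4-dimethylhex-3-en-2-one F1.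
- Reduction with the (S)-configured oxazaborolidine and BH3·SMe2 should give (2R,3Z)-6-(1,3-dioxolan-2-yl)-3,4-dimethylhex-3-en-2-ol F2.
- Esterification with hex-5-enoic acid (EDC·HCl, DMAP) gives (2R,3Z)-6-(1,3-dioxolan-2-yl)-3,4-dimethylhex-3-en-2-yl hex-5-enoate F3.
- The acyclic Ireland–Claisen rearrangement of F3 (LiN(i-Pr)2, THF/DMPU, Me3SiCl, −78 °C → rt) runs through a chair with the carbinol methyl equatorial and the (Z)-ketene acetal. It should transfer the carbinol configuration to C5 and C10 and give (2R,3S,4E)-2-(but-3-en-1-yl)-3-[2-(1,3-dioxolan-2-yl)ethyl]-3,4-dimethylhex-4-enoic acid F4.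
- Ring-closing metathesis with the second-generation Grubbs catalyst between the terminal alkene and the propenyl group forms C3=C4, expels propene and gives 18.

Ring A is then closed by metathesis and not by the sigmatropic bond, which removes the strain of the bicyclic boat.

**Step 14.** The dialdehyde may undergo intramolecular aldol reaction or epimerisation at C10 before electron transfer, and facial control at C9 in the ketyl coupling may be incomplete, because it rests only on the avoidance of a syn-axial contact with the C5 methyl. The fallback sets out from 21 and returns at 22, replacing radical coupling by umpolung: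
- An intramolecular acyloin cyclisation catalysed by the carbene from 3-benzyl-5-(2-hydroxyethyl)-4-methylthiazolium chloride and Et3N is used. The unhindered C8 aldehyde forms the acyl-anion equivalent and adds to the C9 aldehyde. This should give 9α-hydroxy-11,12,13-trinoreremophil-3-en-8-one F5, whose C9 hydroxyl can settle equatorial through the enol.
- LiBH(s-Bu)3 then reduces the C8 ketone from the equatorial side to diol 22.

**Step 16.** The rate difference between the vicinal 8- and 9-hydroxyls is only kinetic, so silylation may spill over to the axial 8-OH or stop short at the 9-OH next to the ring fusion. The fallback sets out from 23 and returns at 24, blocking O8 instead of relying on rates: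
- Trimethyl orthoacetate (1.1 equiv) and a trace of camphorsulfonic acid convert the cis-8,9-diol into the cyclic 8,9-orthoacetate of the triol F6.
- Mild aqueous acetic acid opens the orthoester to the axial ester, 8α-acetoxy-11,12,13-trinoreremophilane-3α,9α-diol F7.
- t-BuMe2SiOTf and 2,6-lutidine give 8α-acetoxy-3α,9α-bis(tert-butyldimethylsilyloxy)-11,12,13-trinoreremophilane F8.
- i-Bu2AlH at −78 °C removes the acetate and gives 24.

**Step 18.** Proton transfer may move the enolate toward C9, the new double bond may migrate into conjugation with C8 under the basic conditions, or the hindered enolate may couple too slowly. The fallback sets out from 25 and returns at 27: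
- Aldol addition of the zinc enolate (LiN(i-Pr)2, ZnCl2, then acetone, −78 °C) gives 3α,9α-bis(tert-butyldimethylsilyloxy)-11-hydroxy-7βH-eremophilan-8-one F9.
- Dehydration (MeSO2Cl, Et3N, then DBU) gives the conjugated 3α,9α-bis(tert-butyldimethylsilyloxy)eremophil-7(11)-en-8-one F10.
- Deconjugation through the dienolate (KOt-Bu, t-BuOH/THF) with kinetic α-protonation by acetic acid at −78 °C gives 27.

**Step 21.** The acyl group may also go onto the 8-OH or migrate between O9 and O8, and DMAP may add to the activated ynoic acid. The fallback sets out from 28 and returns at 31: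
- The 8-OH is protected with 4-methoxybenzyl trichloroacetimidate and catalytic La(OTf)3 to give the 8α-(4-methoxybenzyl) ether of 28, F11.
- n-Bu4NF gives the 8α-(4-methoxybenzyloxy)-3α,9α-diol F12.
- Esterification of both free hydroxyls with 30 (EDC·HCl, DMAP) gives the 8α-(4-methoxybenzyloxy) bis(hex-2-ynoate) F13.
- DDQ in wet CH2Cl2 removes the benzyl ether and gives 31.

## Further compounds

F1 | step 10 | (3Z)-6-(1,3-dioxolan-2-yl)-3,4-dimethylhex-3-en-2-one | CC(=O)/C(C)=C(C)\CCC1OCCO1
F2 | step 10 | (2R,3Z)-6-(1,3-dioxolan-2-yl)-3,4-dimethylhex-3-en-2-ol | C[C@@H](O)/C(C)=C(C)\CCC1OCCO1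
F3 | step 10 | (2R,3Z)-6-(1,3-dioxolan-2-yl)-3,4-dimethylhex-3-en-2-yl hex-5-enoate | C=CCCCC(=O)O[C@H](C)/C(C)=C(C)\CCC1OCCO1
F4 | step 10 | (2R,3S,4E)-2-(but-3-en-1-yl)-3-[2-(1,3-dioxolan-2-yl)ethyl]-3,4-dimethylhex-4-enoic acid | O1CCOC1CC[C@](C)(/C(C)=C/C)[C@@H](CCC=C)C(=O)O
F5 | step 14 | 9α-hydroxy-11,12,13-trinoreremophil-3-en-8-one | C1C[C@]2(C)C(C)=CCC[C@H]2[C@H](O)C1=O
F6 | step 16 | 8α,9α-(1-methoxyethylidenedioxy)-11,12,13-trinoreremophilan-3α-ol (either configuration at the orthoester carbon) | C1C[C@]2(C)[C@@H](C)[C@H](O)CC[C@H]2[C@@H]3OC(C)(OC)O[C@H]13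
F7 | step 16 | 8α-acetoxy-11,12,13-trinoreremophilane-3α,9α-diol | C1C[C@]2(C)[C@@H](C)[C@H](O)CC[C@H]2[C@H](O)[C@@H]1OC(C)=O
F8 | step 16 | 8α-acetoxy-3α,9α-bis(tert-butyldimethylsilyloxy)-11,12,13-trinoreremophilane | C1C[C@]2(C)[C@@H](C)[C@H](O[Si](C)(C)C(C)(C)C)CC[C@H]2[C@H](O[Si](C)(C)C(C)(C)C)[C@@H]1OC(C)=O
F9 | step 18 | 3α,9α-bis(tert-butyldimethylsilyloxy)-11-hydroxy-7βH-eremophilan-8-one | CC(C)(O)[C@@H]1C[C@]2(C)[C@@H](C)[C@H](O[Si](C)(C)C(C)(C)C)CC[C@H]2[C@H](O[Si](C)(C)C(C)(C)C)C1=O
F10 | step 18 | 3α,9α-bis(tert-butyldimethylsilyloxy)eremophil-7(11)-en-8-one | CC(C)=C1C[C@]2(C)[C@@H](C)[C@H](O[Si](C)(C)C(C)(C)C)CC[C@H]2[C@H](O[Si](C)(C)C(C)(C)C)C1=O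
F11 | step 21 | 3α,9α-bis(tert-butyldimethylsilyloxy)-8α-(4-methoxybenzyloxy)-7βH-eremophil-11-ene | C=C(C)[C@@H]1C[C@]2(C)[C@@H](C)[C@H](O[Si](C)(C)C(C)(C)C)CC[C@H]2[C@H](O[Si](C)(C)C(C)(C)C)[C@@H]1OCc1ccc(OC)cc1
F12 | step 21 | 8α-(4-methoxybenzyloxy)-7βH-eremophil-11-ene-3α,9α-diol | C=C(C)[C@@H]1C[C@]2(C)[C@@H](C)[C@H](O)CC[C@H]2[C@H](O)[C@@H]1OCc1ccc(OC)cc1
F13 | step 21 | 8α-(4-methoxybenzyloxy)-7βH-eremophil-11-ene-3α,9α-diyl bis(hex-2-ynoate) | C=C(C)[C@@H]1C[C@]2(C)[C@@H](C)[C@H](OC(=O)C#CCCC)CC[C@H]2[C@H](OC(=O)C#CCCC)[C@@H]1OCc1ccc(OC)cc1
A1 | alternative 1 | trans-fused 3α-(tert-butyldimethylsilyloxy)-4β-methyl-8-[tri(propan-2-yl)silyloxy]octal-8-ene-5β-carbaldehyde (eremophilane numbering, 10α-H) | C1C[C@]2(C=O)[C@@H](C)[C@H](O[Si](C)(C)C(C)(C)C)CC[C@H]2C=C1O[Si](C(C)C)(C(C)C)C(C)C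
A2 | alternative 1 | (3R,4R,7E)-4-[(tert-butyldimethylsilyl)oxy]-3-methyl-2-methylidene-9-{[tri(propan-2-yl)silyl]oxy}deca-7,9-dienal | C=C(C=O)[C@@H](C)[C@H](O[Si](C)(C)C(C)(C)C)CC/C=C/C(=C)O[Si](C(C)C)(C(C)C)C(C)C
A3 | alternative 2 | trans-fused 8-methoxy-4β,5β-dimethyloctal-7-ene-3,6,9-trione (eremophilane numbering, 10α-H) | COC1=CC(=O)[C@]2(C)[C@@H](C)C(=O)CC[C@H]2C1=O
A4 | alternative 2 | 2-methoxy-5-methylcyclohexa-2,5-diene-1,4-dione | COC1=CC(=O)C(C)=CC1=O
A5 | alternative 2 | trimethyl{[(3Z)-penta-1,3-dien-3-yl]oxy}silane | C/C=C(\O[Si](C)(C)C)C=C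
A6 | alternative 3 | 4β,5β-dimethyl-11,12,13-trinoreremophil-9-ene-3,8-dione | C1C[C@]2(C)[C@@H](C)C(=O)CCC2=CC1=O
A7 | alternative 3 | (7aS)-7a-methyl-2,3,7,7a-tetrahydro-1H-indene-1,5(6H)-dione | C1C[C@]2(C)C(=O)CCC2=CC1=O
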